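The target SMILES is read as procyanidin B3 3,3'-digallate: two (2R,3S)-catechin gallate units joined 4α→8. The route opens ring C of the catechin unit at C3–C4 and O1–C8a, exploiting the ortho pair on ring A formed by the benzylic carbon C4 and the oxygen-bearing carbon C8a. A ring A benzylic bromide carrying an ortho aryl bromide meets the enolate of the ring B acetophenone, which supplies C3 and O1: C-benzylation and copper-catalysed enolate O-arylation in one flask close ring C as a flav-2-ene. Asymmetric hydroboration sets C2 and C3 trans; the resulting benzylated catechin gallate serves as nucleophile and, after C4 oxidation, as electrophile for the dimerisation, and hydrogenolysis ends the route.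

Key step: step 4

Remark: both flavan units are 2R,3S (2,3-trans) and the upper unit is 4S (3,4-trans, 4α).
Assumption: IpcBH2 made from (+)-α-pinene is taken to attack alkene 7 with the facial sense it shows towards 1-arylcycloalkenes (ring O1 in the place of a ring CH2), which gives 2R,3S; if the sense is the reverse, the reagent from (−)-α-pinene is used and nothing else changes.
Assumption: compounds 1, 5 and 10 are taken as commercially available.

Step 1
Reactants: 1 1,3-bis(benzyloxy)-5-bromobenzene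
Product: 2 2,4-bis(benzyloxy)-6-bromobenzaldehyde
Conditions: POCl3, DMF, 0 → 70 °C; then aq. NaOH, 0 °C
Reagents that add atoms: N,N-dimethylformamide CN(C)C=O; water O
Why: Vilsmeier–Haack formylation, in which the chloroiminium ion should attack the carbon para to one benzyloxy group and ortho to the other (next to bromine), which is less hindered than the carbon between the two ethers.

Step 2
Reactants: 2 2,4-bis(benzyloxy)-6-bromobenzaldehyde
Product: 3 [2,4-bis(benzyloxy)-6-bromophenyl]methanol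
Conditions: NaBH4, THF/MeOH, 0 °C
Reagents that add atoms: none
Why: Borohydride reduction of an aryl aldehyde, to which the aryl bromide and the benzyl ethers are inert.

Step 3
Reactants: 3 [2,4-bis(benzyloxy)-6-bromophenyl]methanol
Product: 4 1,5-bis(benzyloxy)-3-bromo-2-(bromomethyl)benzene
Conditions: PBr3, Et2O, 0 °C; used crude at once
Reagents that add atoms: phosphorus tribromide BrP(Br)Br
Why: Conversion of a benzylic alcohol into the bromide through its phosphite ester (SN2), with the labile electron-rich benzylic bromide carried on without chromatography.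

Step 4
Reactants: 5 1-[3,4-bis(benzyloxy)phenyl]ethanone; 4 1,5-bis(benzyloxy)-3-bromo-2-(bromomethyl)benzene
Product: 7 5,7-bis(benzyloxy)-2-[3,4-bis(benzyloxy)phenyl]-4H-chromene, via bromo ketone 6 (not isolated)
Conditions: 5 (1.3 equiv), KN(SiMe3)2, THF, −78 °C; 4, −78 → 0 °C; then KN(SiMe3)2, CuI (10 mol %), 1,10-phenanthroline (20 mol %), toluene, 90 °C, same flask
Reagents that add atoms: none
Why: Proposed new method: the potassium enolate of 5 is C-benzylated by the benzylic bromide of 4 (SN2, forming C3–C4) to give 6, whose enolate then undergoes copper-catalysed intramolecular O-arylation at the aryl bromide (oxidative addition of the C8a–Br bond to an O-bound monovalent copper enolate, then C–O reductive elimination from trivalent copper, forming O1–C8a); the closest known reaction type is the CuI-catalysed domino C-benzylation/O-arylation of β-keto esters with 2-bromobenzyl bromides to 4H-chromenes, carried over here to a simple aryl ketone by preforming each enolate with a strong amide base. Ring C is closed by attack of the enolate oxygen on C8a in a six-membered, exo-type closure, whereas carbon arylation would need a four-membered ring and is excluded. No stereocentre is formed. The step needs C- over O-benzylation, mono- over dialkylation and a Z-enolate of 6 (oxygen cis to the new CH2 group); a soft benzylic bromide with a potassium enolate in THF, the excess of 5, and the allylic strain that makes aryl ketone enolates Z should secure these.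

Step 5
Reactants: 7 5,7-bis(benzyloxy)-2-[3,4-bis(benzyloxy)phenyl]-4H-chromene
Product: 9 (2R,3S)-5,7-bis(benzyloxy)-2-[3,4-bis(benzyloxy)phenyl]chroman-3-ol, via dialkylborane 8 (not isolated)
Conditions: IpcBH2 [prepared beforehand from (+)-α-pinene], THF, −25 °C; then NaOH, H2O2, 0 °C → rt
Reagents that add atoms: hydrogen peroxide OO
Why: Asymmetric hydroboration–oxidation with monoisopinocampheylborane, as used for trisubstituted aryl cycloalkenes: boron adds to C3 (β to the ring oxygen, the less substituted carbon) and hydrogen to C2 on the same face, so the 2-aryl and 3-hydroxyl groups should end up trans, the chiral borane selects the alkene face that gives 2R,3S, and oxidation replaces boron with retention.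

Step 6
Reactants: 9 (2R,3S)-5,7-bis(benzyloxy)-2-[3,4-bis(benzyloxy)phenyl]chroman-3-ol; 10 3,4,5-tris(benzyloxy)benzoic acid
Product: 11 (2R,3S)-5,7-bis(benzyloxy)-2-[3,4-bis(benzyloxy)phenyl]chroman-3-yl 3,4,5-tris(benzyloxy)benzoate
Conditions: DCC, DMAP (cat.), CH2Cl2, 0 °C → rt
Reagents that add atoms: none
Why: Steglich esterification of the unhindered equatorial secondary alcohol, which touches no stereocentre.

Step 7
Reactants: 11 (2R,3S)-5,7-bis(benzyloxy)-2-[3,4-bis(benzyloxy)phenyl]chroman-3-yl 3,4,5-tris(benzyloxy)benzoate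
Product: 12 (2R,3S,4S)-5,7-bis(benzyloxy)-2-[3,4-bis(benzyloxy)phenyl]-4-(2-ethoxyethoxy)chroman-3-yl 3,4,5-tris(benzyloxy)benzoate
Conditions: DDQ, 2-ethoxyethanol, CH2Cl2, rt
Reagents that add atoms: 2-ethoxyethanol CCOCCO
Why: Benzylic oxidation with DDQ, in which hydride abstraction from C4 gives a cation stabilised by the 5,7-dioxygenated ring A that the alcohol should trap mainly axially (4β, drawn), the configuration at C4 being lost again in the next step.

Step 8
Reactants: 12 (2R,3S,4S)-5,7-bis(benzyloxy)-2-[3,4-bis(benzyloxy)phenyl]-4-(2-ethoxyethoxy)chroman-3-yl 3,4,5-tris(benzyloxy)benzoate; 11 (2R,3S)-5,7-bis(benzyloxy)-2-[3,4-bis(benzyloxy)phenyl]chroman-3-yl 3,4,5-tris(benzyloxy)benzoate (in excess)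
Product: 13 (2R,3S,4S)-5,7-bis(benzyloxy)-2-[3,4-bis(benzyloxy)phenyl]-4-{(2R,3S)-5,7-bis(benzyloxy)-2-[3,4-bis(benzyloxy)phenyl]-3-[3,4,5-tris(benzyloxy)benzoyloxy]chroman-8-yl}chroman-3-yl 3,4,5-tris(benzyloxy)benzoate
Conditions: Me3SiOTf (cat.), CH2Cl2, −78 °C; 11 (3 equiv)
Reagents that add atoms: none
Why: Lewis-acid-promoted Friedel–Crafts-type flavan coupling, in which Me3SiOTf ionises the C4 ether and C8 of 11 (the most nucleophilic and accessible position of its ring A) should attack the cation trans to the neighbouring 3-O-galloyl group, which shields the β-face also through acyloxonium participation, so that C4 is set as 4α (4S), while the excess of 11 suppresses oligomerisation.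

Step 9
Reactants: 13 the tetradeca-O-benzyl dimer of step 8
Product: 14 (2R,3S,4S)-2-(3,4-dihydroxyphenyl)-4-[(2R,3S)-2-(3,4-dihydroxyphenyl)-5,7-dihydroxy-3-(3,4,5-trihydroxybenzoyloxy)chroman-8-yl]-5,7-dihydroxychroman-3-yl 3,4,5-trihydroxybenzoate
Conditions: H2 (1 atm), Pd(OH)2/C, THF/MeOH/H2O, rt
Reagents that add atoms: none
Why: Catalytic hydrogenolysis of the fourteen benzyl ethers, under which the two esters, the interflavan C–C bond and the ring C ethers should survive.

Compound list
1 | 1,3-bis(benzyloxy)-5-bromobenzene | Brc1cc(OCc2ccccc2)cc(OCc2ccccc2)c1 | starting material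
2 | 2,4-bis(benzyloxy)-6-bromobenzaldehyde | O=Cc1c(Br)cc(OCc2ccccc2)cc1OCc1ccccc1 | intermediate
3 | [2,4-bis(benzyloxy)-6-bromophenyl]methanol | OCc1c(Br)cc(OCc2ccccc2)cc1OCc1ccccc1 | intermediate
4 | 1,5-bis(benzyloxy)-3-bromo-2-(bromomethyl)benzene | BrCc1c(Br)cc(OCc2ccccc2)cc1OCc1ccccc1 | intermediate
5 | 1-[3,4-bis(benzyloxy)phenyl]ethanone | CC(=O)c1ccc(OCc2ccccc2)c(OCc2ccccc2)c1 | starting material
6 | 3-[2,4-bis(benzyloxy)-6-bromophenyl]-1-[3,4-bis(benzyloxy)phenyl]propan-1-one (not isolated) | O=C(CCc1c(Br)cc(OCc2ccccc2)cc1OCc1ccccc1)c1ccc(OCc2ccccc2)c(OCc2ccccc2)c1 | intermediate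
7 | 5,7-bis(benzyloxy)-2-[3,4-bis(benzyloxy)phenyl]-4H-chromene | C1=C(c2ccc(OCc3ccccc3)c(OCc3ccccc3)c2)Oc2cc(OCc3ccccc3)cc(OCc3ccccc3)c2C1 | intermediate
8 | isopinocampheyl[trans-5,7-bis(benzyloxy)-2-(3,4-bis(benzyloxy)phenyl)chroman-3-yl]borane, C2 S, boron on the face later taken by the hydroxyl group (not isolated) | C[C@H]1[C@H](B[C@H]2Cc3c(OCc4ccccc4)cc(OCc4ccccc4)cc3O[C@@H]2c2ccc(OCc3ccccc3)c(OCc3ccccc3)c2)C[C@@H]2C[C@H]1C2(C)C | intermediate
9 | (2R,3S)-5,7-bis(benzyloxy)-2-[3,4-bis(benzyloxy)phenyl]chroman-3-ol | O[C@H]1Cc2c(OCc3ccccc3)cc(OCc3ccccc3)cc2O[C@@H]1c1ccc(OCc2ccccc2)c(OCc2ccccc2)c1 | intermediate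
10 | 3,4,5-tris(benzyloxy)benzoic acid | OC(=O)c1cc(OCc2ccccc2)c(OCc2ccccc2)c(OCc2ccccc2)c1 | starting material
11 | (2R,3S)-5,7-bis(benzyloxy)-2-[3,4-bis(benzyloxy)phenyl]chroman-3-yl 3,4,5-tris(benzyloxy)benzoate | O=C(O[C@H]1Cc2c(OCc3ccccc3)cc(OCc3ccccc3)cc2O[C@@H]1c1ccc(OCc2ccccc2)c(OCc2ccccc2)c1)c1cc(OCc2ccccc2)c(OCc2ccccc2)c(OCc2ccccc2)c1 | intermediate
12 | (2R,3S,4S)-5,7-bis(benzyloxy)-2-[3,4-bis(benzyloxy)phenyl]-4-(2-ethoxyethoxy)chroman-3-yl 3,4,5-tris(benzyloxy)benzoate | O=C(O[C@H]1[C@@H](OCCOCC)c2c(OCc3ccccc3)cc(OCc3ccccc3)cc2O[C@@H]1c1ccc(OCc2ccccc2)c(OCc2ccccc2)c1)c1cc(OCc2ccccc2)c(OCc2ccccc2)c(OCc2ccccc2)c1 | intermediate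
13 | tetradeca-O-benzyl procyanidin B3 3,3'-digallate, upper unit 2R,3S,4S, lower unit 2R,3S, 4α→8 | O=C(O[C@H]1[C@H](c2c(OCc3ccccc3)cc(OCc3ccccc3)c3c2O[C@H](c2ccc(OCc4ccccc4)c(OCc4ccccc4)c2)[C@@H](OC(=O)c2cc(OCc4ccccc4)c(OCc4ccccc4)c(OCc4ccccc4)c2)C3)c2c(OCc3ccccc3)cc(OCc3ccccc3)cc2O[C@@H]1c1ccc(OCc2ccccc2)c(OCc2ccccc2)c1)c1cc(OCc2ccccc2)c(OCc2ccccc2)c(OCc2ccccc2)c1 | intermediate
14 | procyanidin B3 3,3'-digallate, upper unit 2R,3S,4S, lower unit 2R,3S, 4α→8 | O=C(O[C@H]1[C@H](c2c(O)cc(O)c3c2O[C@H](c2ccc(O)c(O)c2)[C@@H](OC(=O)c2cc(O)c(O)c(O)c2)C3)c2c(O)cc(O)cc2O[C@@H]1c1ccc(O)c(O)c1)c1cc(O)c(O)c(O)c1 | target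

Total step count: 9. Longest linear sequence: 9 steps (1 → 2 → 3 → 4 → 7 → 9 → 11 → 12 → 13 → 14); 5 and 10 enter at steps 4 and 6.

Steps most likely to fail

Step 4. The first stage may suffer dialkylation or O-benzylation of the enolate. The second stage may stall, with protodebromination of the aryl bromide instead of C–O bond formation from the weakly acidic ketone. The fallback sets out from 5 and 4, comes back at 7, and keeps both bonds formed in one operation by the known reaction on its proven substrate class. Ketone 5 is carboxylated with diallyl carbonate and NaH in THF to allyl 3-[3,4-bis(benzyloxy)phenyl]-3-oxopropanoate F1. F1 and 4 are combined under the established CuI/Cs2CO3 domino conditions in DMF at 80–100 °C. There the doubly activated carbon is benzylated to allyl 2-[2,4-bis(benzyloxy)-6-bromobenzyl]-3-[3,4-bis(benzyloxy)phenyl]-3-oxopropanoate F2, which cyclises in the same flask by enol O-arylation to allyl 5,7-bis(benzyloxy)-2-[3,4-bis(benzyloxy)phenyl]-4H-chromene-3-carboxylate F3. Allyl transfer to morpholine with Pd(PPh3)4 frees 5,7-bis(benzyloxy)-2-[3,4-bis(benzyloxy)phenyl]-4H-chromene-3-carboxylic acid F4. This vinylogous carbonic acid should lose CO2 on gentle warming with a trace of AcOH (protonation at C3, then decarboxylation of the β-oxocarbenium acid) to give 7.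

Step 5. The chiral borane may discriminate the faces of the enol ether poorly. The β-aryloxy borane 8 may also lose the ring oxygen by β-elimination before it is oxidised; it is therefore kept cold and oxidised at once. The fallback sets out from 7 and comes back at 9, replacing asymmetric induction by resolution. Hydroboration–oxidation with BH3·SMe2 (THF, 0 °C; then NaOH, H2O2) gives the racemic trans alcohol, that is 9 together with its enantiomer (2S,3R)-5,7-bis(benzyloxy)-2-[3,4-bis(benzyloxy)phenyl]chroman-3-ol F5. Esterification of the mixture with (S)-2-methoxy-2-phenylacetic acid (DCC, DMAP) gives two diastereomers, separated by chromatography or crystallisation: (2R,3S)-5,7-bis(benzyloxy)-2-[3,4-bis(benzyloxy)phenyl]chroman-3-yl (S)-2-methoxy-2-phenylacetate F6 and (2S,3R)-5,7-bis(benzyloxy)-2-[3,4-bis(benzyloxy)phenyl]chroman-3-yl (S)-2-methoxy-2-phenylacetate F7. Saponification of F6 (LiOH, THF/MeOH/H2O) returns 9.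

Step 7. Hydride abstraction next to the electron-withdrawing ester may be slow. The acyloxonium ion may be captured as an orthoester, and benzyl ethers may be lost oxidatively on long exposure to DDQ. The fallback sets out from 9 and comes back at 12, reversing the order of oxidation and acylation. DDQ and 2-ethoxyethanol in CH2Cl2 oxidise the free alcohol 9 to (2R,3S,4S)-5,7-bis(benzyloxy)-2-[3,4-bis(benzyloxy)phenyl]-4-(2-ethoxyethoxy)chroman-3-ol F8. F8 is then esterified with 10 (DCC, DMAP, CH2Cl2) to give 12.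

Further compounds
F1 | step 4 | allyl 3-[3,4-bis(benzyloxy)phenyl]-3-oxopropanoate | C=CCOC(=O)CC(=O)c1ccc(OCc2ccccc2)c(OCc2ccccc2)c1
F2 | step 4 | allyl 2-[2,4-bis(benzyloxy)-6-bromobenzyl]-3-[3,4-bis(benzyloxy)phenyl]-3-oxopropanoate | C=CCOC(=O)C(Cc1c(Br)cc(OCc2ccccc2)cc1OCc1ccccc1)C(=O)c1ccc(OCc2ccccc2)c(OCc2ccccc2)c1
F3 | step 4 | allyl 5,7-bis(benzyloxy)-2-[3,4-bis(benzyloxy)phenyl]-4H-chromene-3-carboxylate | C=CCOC(=O)C1=C(c2ccc(OCc3ccccc3)c(OCc3ccccc3)c2)Oc2cc(OCc3ccccc3)cc(OCc3ccccc3)c2C1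
F4 | step 4 | 5,7-bis(benzyloxy)-2-[3,4-bis(benzyloxy)phenyl]-4H-chromene-3-carboxylic acid | OC(=O)C1=C(c2ccc(OCc3ccccc3)c(OCc3ccccc3)c2)Oc2cc(OCc3ccccc3)cc(OCc3ccccc3)c2C1
F5 | step 5 | (2S,3R)-5,7-bis(benzyloxy)-2-[3,4-bis(benzyloxy)phenyl]chroman-3-ol | O[C@@H]1Cc2c(OCc3ccccc3)cc(OCc3ccccc3)cc2O[C@H]1c1ccc(OCc2ccccc2)c(OCc2ccccc2)c1
F6 | step 5 | (2R,3S)-5,7-bis(benzyloxy)-2-[3,4-bis(benzyloxy)phenyl]chroman-3-yl (S)-2-methoxy-2-phenylacetate | CO[C@@H](c1ccccc1)C(=O)O[C@H]1Cc2c(OCc3ccccc3)cc(OCc3ccccc3)cc2O[C@@H]1c1ccc(OCc2ccccc2)c(OCc2ccccc2)c1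
F7 | step 5 | (2S,3R)-5,7-bis(benzyloxy)-2-[3,4-bis(benzyloxy)phenyl]chroman-3-yl (S)-2-methoxy-2-phenylacetate | CO[C@@H](c1ccccc1)C(=O)O[C@@H]1Cc2c(OCc3ccccc3)cc(OCc3ccccc3)cc2O[C@H]1c1ccc(OCc2ccccc2)c(OCc2ccccc2)c1
F8 | step 7 | (2R,3S,4S)-5,7-bis(benzyloxy)-2-[3,4-bis(benzyloxy)phenyl]-4-(2-ethoxyethoxy)chroman-3-ol | O[C@H]1[C@@H](OCCOCC)c2c(OCc3ccccc3)cc(OCc3ccccc3)cc2O[C@@H]1c1ccc(OCc2ccccc2)c(OCc2ccccc2)c1
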